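The runs are simulated for an exercise.

Slowness in the earlier runs was of an odd kind. In the delta run the electrophile was down to 54% by 4.00 h, yet it still stood at 45% at 15.0 h, although the nucleophile was charged in excess.

| flask | electrophile | nucleophile | protic impurity | remark | time |
|---|---|---|---|---|---|
| epsilon | 0.20 M | 0.19 M | 0.010 M | run made earlier |  |
| beta | 0.20 M | 0.35 M | 0.010 M | run made earlier |  |
| delta | 0.20 M | 0.67 M | 0.010 M | run made earlier |  |
| south-west | 0.20 M | 0.180 M | 0.0100 M |  | 30 h |
| south | 0.20 M | 0.360 M | 0.0100 M |  | 30 h |
| north-west | 0.20 M | 0.720 M | 0.0100 M |  | 30 h |

| run | time / h | electrophile / % | product / % |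
|---|---|---|---|
| epsilon | 1.33 | 87 | 10 |
| epsilon | 3.00 | 83 | 17 |
| epsilon | 6.00 | 75 | 22 |
| epsilon | 15.0 | 72 | 32 |
| beta | 2.00 | 77 | 21 |
| beta | 5.00 | 66 | 31 |
| beta | 10.0 | 63 | 39 |
| beta | 15.0 | 58 | 40 |
| delta | 4.00 | 54 | 46 |
| delta | 8.00 | 46 | 52 |
| delta | 12.0 | 46 | 58 |
| delta | 15.0 | 45 | 54 |

(readings scatter by 1.5 percentage points)

- the numbers in the tables scatter by 1.5 percentage points (one standard deviation)

- part of the electrophile that has reacted at the end, south-west
- part of the electrophile that has reacted at the end, south
- part of the electrophile that has reacted at the end, north-west
- what raising the concentration of nucleophile from its lowest to its highest value here does to the part of the electrophile that has reacted (changes below 5 percentage points count as none) (it falls / it rises / no change)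

Each run stalled, and the stall moved with the charge of nucleophile, so I froze one quantity. With the electrophile held at 0.20 M, the last beta reading gives 0.483 M, the even-odds charge: the nucleophile charge at which reacted and unreacted electrophile stand equal at the stall. The dimensionless number is then the nucleophile charged over this charge, and if that number is G, the reacted part is G/(1+G).

I tested whether this one number was enough. It gives 28.2% for the epsilon run, where 28.0% was read, and 58.1% for the delta run, where 55.0% was read. That second gap is 3.1 percentage points against a scatter of 1.5 points, so the number was usable but a little rough. I reckoned 27.1% for south-west, 42.7% for south and 59.8% for north-west.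

The forecast gave 30%, 43% and 58%, higher than mine at south-west, and its trend was that it rises. Its reasoning said “so I interpolate empirically on the plateaus rather than trust a single K”.

The flasks gave 29.3%, 45.0% and 60.7%, so it rises, by 31 points.

    nucleophile + protic impurity → quenched reagent (k = 0.100 M⁻¹ min⁻¹)
    electrophile + nucleophile → acid set free + product (k = 0.0100 M⁻¹ min⁻¹)
    2 nucleophile → homo dimer (k = 0.0110 M⁻¹ min⁻¹)
    nucleophile + acid set free ⇌ protonated nucleophile, settled at all times (K = 14000 M⁻¹)

In north-west just after the start, dimer formation used nucleophile 7.9 times as fast as the addition did. By 30.0 h that ratio in north-west was 0.11, with 0.57% of the nucleophile's charge left free against 39% of the electrophile's and 0.233 M of homo dimer and 0.119 M of protonated nucleophile standing in the flask, and the electrophile's half-life by addition was then 12 d, long against 30 h. For the neighbour of north-west with 0.29 M of nucleophile, the even-odds charge 0.483 M gives 37.5%, and that flask reached 39.9%.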